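Ring B (phenol ring: C1 OH, C2 Br, C3 H, C4 Br, C5 H, C6 O-aryl) is not joined to ring A by an arene coupling but grown on the ring A oxygen. Its C6(OAr)–C5(H)–C4(Br)–C3(H) run is C3–C6 of a 2-pyrone. A thermal Diels–Alder reaction with pinacol ethynylboronate and loss of CO2 forms the C1–C6 and C2–C3 bonds in one operation and gives the benzene ring with boron on C1, the future hydroxyl carbon. The precursor is 5-bromo-3-(2,3,4-tribromo-6-methoxyphenoxy)-2-pyrone, made from tribromoguaiacol, methyl chloroacetate and a bromomalonaldehyde enol ether. Oxidation of the C–B bond and one bromination ortho to the hydroxyl finish the target.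

Key step: step 5

Remarks on the chemistry:
- Free bromomalonaldehyde is an acidic enol that would protonate an ester enolate, and an aryloxyacetate is too weakly acidic for an amine-catalysed condensation. The dialdehyde is therefore used as its isopropyl enol ether and the ester as its preformed lithium enolate.
- Assumption: 6 is drawn as the Z isomer (Br and O-iPr cis). Its geometry and that of 7 and 8 is erased on ring closure and does not matter.

Step 1
Reactants: 1 guaiacol
Product: 2 2,3,4-tribromo-6-methoxyphenol (4,5,6-tribromoguaiacol)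
Conditions: Br2 (3.1 equiv), AcOH, 15 °C to rt
Reagents that add atoms: bromine, BrBr
Why: Electrophilic aromatic bromination; the positions para to OH, ortho to OH and para to OMe are the three most activated ones of guaiacol, and the position next to OMe alone reacts last, so three equivalents should stop at this pattern.

Step 2
Reactants: 2 2,3,4-tribromo-6-methoxyphenol; 3 methyl chloroacetate
Product: 4 methyl 2-(2,3,4-tribromo-6-methoxyphenoxy)acetate
Conditions: K2CO3, KI (cat.), DMF, 60 °C
Reagents that add atoms: none
Why: Williamson ether synthesis (SN2) of an acidic phenoxide on an activated primary chloride with iodide catalysis; the phenol oxygen is the only nucleophilic site.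

Step 3
Reactants: 5 bromomalonaldehyde
Product: 6 (Z)-2-bromo-3-isopropoxyprop-2-enal
Conditions: i-PrOH, TsOH·H2O (cat.), cyclohexane, reflux, Dean–Stark
Reagents that add atoms: isopropanol, CC(C)O
Why: Acid-catalysed vinylogous esterification of the enol form of the 1,3-dialdehyde with azeotropic removal of water; it masks the acidic enol and leaves an aldehyde that an enolate can attack.

Step 4
Reactants: 4 methyl 2-(2,3,4-tribromo-6-methoxyphenoxy)acetate; 6 (Z)-2-bromo-3-isopropoxyprop-2-enal
Product: 9 5-bromo-3-(2,3,4-tribromo-6-methoxyphenoxy)-2H-pyran-2-one, via aldol adduct 7 (not isolated), via bromo enal ester 8 (not isolated)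
Conditions: LiN(SiMe3)2 (1.1 equiv), THF, −78 °C, then 6; 2 M HCl, THF, 0 °C to rt; crude, TsOH·H2O (cat.), PhMe, 80 °C
Reagents that add atoms: water, O
Why: Aldol addition of the lithium ester enolate to the aldehyde, acid hydrolysis of the γ-alkoxy allylic alcohol with 1,3-transposition to the 2-bromo enal, then enolization to the dienol and lactonization with loss of methanol; attack at either end of the masked dialdehyde leads to the same enal, reversible enolization lets the double bonds reach the geometry that can close, and LiN(SiMe3)2 is too weak a base to metalate ring A.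

Step 5
Reactants: 9 5-bromo-3-(2,3,4-tribromo-6-methoxyphenoxy)-2H-pyran-2-one; 10 ethynylboronic acid pinacol ester
Product: 12 pinacol 4-bromo-2-(2,3,4-tribromo-6-methoxyphenoxy)phenylboronate, via bicyclic lactone 11 (not isolated)
Conditions: 10 (3 equiv), mesitylene, 160 °C, sealed tube, Ar
Reagents that add atoms: none
Why: The C3=C4–C5=C6 diene of the pyrone and the alkyne should combine in a concerted, asynchronous thermal [4+2] cycloaddition to the 2-oxabicyclo[2.2.2]octadienone 11, which at this temperature loses CO2 by retro-[4+2] and aromatizes. The closest known reaction type is the Diels–Alder/decarboxylation of 2-pyrones with alkynylboronates to arylboronic esters, applied here to a pyrone with an aryloxy group at C3. Ring B is closed intermolecularly, both new bonds (C1–C6 and C2–C3 of ring B) being formed suprafacially in the cycloaddition and the lactone bridge then being expelled. No stereocenter remains, since the two bridgehead centres of racemic 11 vanish with the loss of CO2. The step needs the orientation in which the boron-bearing alkyne carbon bonds to pyrone C3: the aryloxy donor at C3 and the bromine at C5 both enlarge the frontier coefficient at C6, which pairs with the unsubstituted, least hindered alkyne carbon, so boron should end ortho to the aryloxy group and para to bromine. No base or metal is present, so the four C–Br bonds and the new C–B bond should survive.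

Step 6
Reactants: 12 pinacol 4-bromo-2-(2,3,4-tribromo-6-methoxyphenoxy)phenylboronate
Product: 13 4-bromo-2-(2,3,4-tribromo-6-methoxyphenoxy)phenol
Conditions: 30% H2O2, NaOH (1 equiv), THF/H2O, 0 °C to rt
Reagents that add atoms: hydrogen peroxide, OO
Why: Oxidation of an arylboronate by hydroperoxide (ate complex, 1,2-shift of the aryl group from boron to oxygen, hydrolysis), which puts the hydroxyl exactly where boron was; aryl bromides and ethers are inert.

Step 7
Reactants: 13 4-bromo-2-(2,3,4-tribromo-6-methoxyphenoxy)phenol
Product: 14 2,4-dibromo-6-(2,3,4-tribromo-6-methoxyphenoxy)phenol (target)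
Conditions: NBS (1.0 equiv), i-Pr2NH (10 mol%), CH2Cl2, 0 °C
Reagents that add atoms: N-bromosuccinimide, O=C1CCC(=O)N1Br
Why: Amine-mediated ortho-selective electrophilic bromination of a phenol; the para position is blocked by bromine, one ortho position carries the aryloxy group, so the hydroxyl should direct to C2, while ring A and the positions activated only by the diaryl ether oxygen are much less reactive.

Compound list
1 | guaiacol (2-methoxyphenol) | COc1ccccc1O | starting material
2 | 2,3,4-tribromo-6-methoxyphenol | COc1cc(Br)c(Br)c(Br)c1O | intermediate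
3 | methyl chloroacetate | COC(=O)CCl | starting material
4 | methyl 2-(2,3,4-tribromo-6-methoxyphenoxy)acetate | COC(=O)COc1c(OC)cc(Br)c(Br)c1Br | intermediate
5 | bromomalonaldehyde (present as its enol) | O=CC(Br)C=O | starting material
6 | (Z)-2-bromo-3-isopropoxyprop-2-enal | O=C/C(Br)=C/OC(C)C | intermediate
7 | methyl (4Z)-4-bromo-3-hydroxy-5-isopropoxy-2-(2,3,4-tribromo-6-methoxyphenoxy)pent-4-enoate, racemic mixture of C2/C3 diastereomers (not isolated) | COC(=O)C(Oc1c(OC)cc(Br)c(Br)c1Br)C(O)/C(Br)=C/OC(C)C | intermediate
8 | methyl 4-bromo-5-oxo-2-(2,3,4-tribromo-6-methoxyphenoxy)pent-3-enoate, racemic, alkene geometry not fixed (not isolated) | COC(=O)C(Oc1c(OC)cc(Br)c(Br)c1Br)C=C(Br)C=O | intermediate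
9 | 5-bromo-3-(2,3,4-tribromo-6-methoxyphenoxy)-2H-pyran-2-one | O=c1occ(Br)cc1Oc1c(OC)cc(Br)c(Br)c1Br | intermediate
10 | ethynylboronic acid pinacol ester | C#CB1OC(C)(C)C(C)(C)O1 | starting material
11 | 7-bromo-5-(4,4,5,5-tetramethyl-1,3,2-dioxaborolan-2-yl)-4-(2,3,4-tribromo-6-methoxyphenoxy)-2-oxabicyclo[2.2.2]octa-5,7-dien-3-one, racemic (not isolated) | O=C1OC2C=C(B3OC(C)(C)C(C)(C)O3)C1(Oc4c(OC)cc(Br)c(Br)c4Br)C=C2Br | intermediate
12 | pinacol 4-bromo-2-(2,3,4-tribromo-6-methoxyphenoxy)phenylboronate | COc1cc(Br)c(Br)c(Br)c1Oc1cc(Br)ccc1B1OC(C)(C)C(C)(C)O1 | intermediate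
13 | 4-bromo-2-(2,3,4-tribromo-6-methoxyphenoxy)phenol | COc1cc(Br)c(Br)c(Br)c1Oc1cc(Br)ccc1O | intermediate
14 | 2,4-dibromo-6-(2,3,4-tribromo-6-methoxyphenoxy)phenol | COc1cc(Br)c(Br)c(Br)c1Oc1cc(Br)cc(Br)c1O | target

Total step count: 7. Longest linear sequence: 6 steps (steps 1, 2, 4, 5, 6, 7); step 3 is a one-step side branch.

Steps most likely to fail

Step 5 (key step). The alkyne may add the other way round (boron-bearing carbon to pyrone C6), or the crowded C3 terminus may slow the cycloaddition so much that thermal decomposition wins. The fallback gives up the cycloaddition and makes the diaryl ether by aromatic substitution. It sets out from 2: the phenoxide of 2 and commercial 4-bromo-2-fluorobenzaldehyde (K2CO3, DMAc, 110 °C) should give, by SNAr at the fluorine ortho to the formyl group, 4-bromo-2-(2,3,4-tribromo-6-methoxyphenoxy)benzaldehyde F1. Baeyer–Villiger oxidation (mCPBA, CH2Cl2, rt) should turn the aldehyde into 4-bromo-2-(2,3,4-tribromo-6-methoxyphenoxy)phenyl formate F2. Methanolysis (K2CO3, MeOH, rt) then gives 13, where the route is rejoined before step 7.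

Step 4. The enolate addition may be reversed or the bromo enal may polymerize before it enolizes and lactonizes, so that ring closure to the pyrone stays incomplete. The fallback replaces the aldol by an olefination and sets out from 2 and 6. Insertion of the carbene from triethyl diazophosphonoacetate into the O–H bond of 2 (Rh2(OAc)4 cat., PhMe, 80 °C) should give ethyl 2-(diethoxyphosphoryl)-2-(2,3,4-tribromo-6-methoxyphenoxy)acetate F3. Horner–Wadsworth–Emmons reaction of F3 with 6 (LiCl, DBU, MeCN, rt) should give ethyl (4Z)-4-bromo-5-isopropoxy-2-(2,3,4-tribromo-6-methoxyphenoxy)penta-2,4-dienoate F4 as a mixture of C2=C3 isomers. Acid (TsOH·H2O, wet PhMe, 80 °C) should hydrolyse the enol ether, equilibrate the push–pull diene and lactonize to 9, where the route is rejoined.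

Step 7. Bromination may also occur para to the diaryl ether oxygen, or a second bromine may enter ring B. The fallback fixes the position by ipso substitution of silicon and sets out from 9. Cycloaddition of 9 with commercial 2-(trimethylsilyl)ethynylboronic acid pinacol ester (mesitylene, 170 °C) should pass through 7-bromo-5-(pinacolboryl)-6-(trimethylsilyl)-4-(2,3,4-tribromo-6-methoxyphenoxy)-2-oxabicyclo[2.2.2]octa-5,7-dien-3-one F5 (not isolated). After loss of CO2 this should give pinacol [4-bromo-2-(2,3,4-tribromo-6-methoxyphenoxy)-6-(trimethylsilyl)phenyl]boronate F6; the orientation is expected from the same polarization as in step 5 but is not secured. Oxidation as in step 6 gives 4-bromo-2-(2,3,4-tribromo-6-methoxyphenoxy)-6-(trimethylsilyl)phenol F7. NBS (CH2Cl2, 0 °C) should then replace the silyl group ortho to the hydroxyl by bromine, which gives 14 directly.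

Further compounds
F1 | step 5 | 4-bromo-2-(2,3,4-tribromo-6-methoxyphenoxy)benzaldehyde | COc1cc(Br)c(Br)c(Br)c1Oc1cc(Br)ccc1C=O
F2 | step 5 | 4-bromo-2-(2,3,4-tribromo-6-methoxyphenoxy)phenyl formate | COc1cc(Br)c(Br)c(Br)c1Oc1cc(Br)ccc1OC=O
F3 | step 4 | ethyl 2-(diethoxyphosphoryl)-2-(2,3,4-tribromo-6-methoxyphenoxy)acetate | CCOC(=O)C(Oc1c(OC)cc(Br)c(Br)c1Br)P(=O)(OCC)OCC
F4 | step 4 | ethyl (4Z)-4-bromo-5-isopropoxy-2-(2,3,4-tribromo-6-methoxyphenoxy)penta-2,4-dienoate | CCOC(=O)C(Oc1c(OC)cc(Br)c(Br)c1Br)=C/C(Br)=C/OC(C)C
F5 | step 7 | 7-bromo-5-(4,4,5,5-tetramethyl-1,3,2-dioxaborolan-2-yl)-6-(trimethylsilyl)-4-(2,3,4-tribromo-6-methoxyphenoxy)-2-oxabicyclo[2.2.2]octa-5,7-dien-3-one, racemic | O=C1OC2C([Si](C)(C)C)=C(B3OC(C)(C)C(C)(C)O3)C1(Oc4c(OC)cc(Br)c(Br)c4Br)C=C2Br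
F6 | step 7 | pinacol [4-bromo-2-(2,3,4-tribromo-6-methoxyphenoxy)-6-(trimethylsilyl)phenyl]boronate | COc1cc(Br)c(Br)c(Br)c1Oc1cc(Br)cc([Si](C)(C)C)c1B1OC(C)(C)C(C)(C)O1
F7 | step 7 | 4-bromo-2-(2,3,4-tribromo-6-methoxyphenoxy)-6-(trimethylsilyl)phenol | COc1cc(Br)c(Br)c(Br)c1Oc1cc(Br)cc([Si](C)(C)C)c1O
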